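Everything rests on opening the ten-membered carbocycle at C5–C6 (germacrane numbering). C6 is at once allylic to the ring-cis C4=C5 alkene and 1,4 to the C12 carbonyl (C6–C7–C11–C12), so one carbonyl addition can build both rings. In the key step an intramolecular Nozaki–Hiyama–Kishi reaction adds the C5 alkenyl iodide to a C6 aldehyde: this closes the cyclodeca-1(10),4-diene ring, sets C6, and the alkoxide then closes the α-methylene-γ-butyrolactone onto the C12 ester. The precursor is an acyclic, fully acylated iodo aldehyde, assembled by an indium Barbier union (C7–C8) of a malic-acid-derived α-hydroxy aldehyde with a Baylis–Hillman-derived allylic bromide.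

Key step: step 15

Remark: atoms are numbered as in germacranolides (C1–C10 ring carbons, C11–C13 the 2-propenoate unit on C7, C14 the ester carbon on C10, C15 the oxymethyl carbon on C4); compounds 1, 2, 7, 13 and 14 are taken as commercially available.

Step 1
Reactants: 1 tert-butyl(diphenyl)(prop-2-yn-1-yloxy)silane; 2 3-bromoprop-1-ene (allyl bromide)
Product: 3 {[(2E)-2-(bromomethylidene)pent-4-en-1-yl]oxy}(tert-butyl)diphenylsilane
Conditions: PdBr2(PhCN)2 (3 mol %), 2 (excess, neat), rt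
Reagents that add atoms: none
Why: Palladium-catalysed bromoallylation of a terminal alkyne (Kaneda reaction): syn bromopalladation by divalent palladium puts Br on the terminal carbon, and insertion of allyl bromide with β-bromide elimination delivers the allyl group cis to Br, which fixes the C4=C5 geometry (Br, later C6, cis to C3).

Step 2
Reactants: 3 {[(2E)-2-(bromomethylidene)pent-4-en-1-yl]oxy}(tert-butyl)diphenylsilane
Product: 4 {[(2E)-2-(iodomethylidene)pent-4-en-1-yl]oxy}(tert-butyl)diphenylsilane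
Conditions: NaI (2 equiv), CuI (5 mol %), trans-N,N′-dimethylcyclohexane-1,2-diamine (10 mol %), 1,4-dioxane, 110 °C
Reagents that add atoms: sodium iodide, [Na+].[I-]
Why: Copper-catalysed halogen exchange (Finkelstein-type) turns alkenyl bromides into alkenyl iodides with retention of geometry and is driven by precipitation of NaBr.

Step 3
Reactants: 4 {[(2E)-2-(iodomethylidene)pent-4-en-1-yl]oxy}(tert-butyl)diphenylsilane
Product: 5 (4E)-4-{[tert-butyl(diphenyl)silyl]oxymethyl}-5-iodopent-4-en-1-ol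
Conditions: 9-BBN, THF, 0 °C → rt; then aq. NaOH, H2O2, 0 °C
Reagents that add atoms: hydrogen peroxide, OO
Why: Anti-Markovnikov hydroboration–oxidation, in which 9-BBN should react only with the monosubstituted terminal alkene and leave the trisubstituted iodoalkene untouched.

Step 4
Reactants: 5 (4E)-4-{[tert-butyl(diphenyl)silyl]oxymethyl}-5-iodopent-4-en-1-ol
Product: 6 (4E)-4-{[tert-butyl(diphenyl)silyl]oxymethyl}-5-iodopent-4-enal
Conditions: Dess–Martin periodinane, NaHCO3, CH2Cl2, 0 °C → rt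
Reagents that add atoms: none
Why: Dess–Martin oxidation of a primary alcohol to the aldehyde under buffered conditions that do not touch the alkenyl iodide or the silyl ether.

Step 5
Reactants: 7 methyl [(4S)-2,2-dimethyl-1,3-dioxolan-4-yl]acetate; 6 (4E)-4-{[tert-butyl(diphenyl)silyl]oxymethyl}-5-iodopent-4-enal
Product: 8 methyl (6E)-6-{[tert-butyl(diphenyl)silyl]oxymethyl}-2-[(4S)-2,2-dimethyl-1,3-dioxolan-4-yl]-3-hydroxy-7-iodohept-6-enoate (mixture of epimers at C2 and C3)
Conditions: LiN(i-Pr)2 (LDA), THF, −78 °C; then 6, −78 °C; aq. NH4Cl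
Reagents that add atoms: none
Why: Aldol addition of the lithium ester enolate, which should be stable to β-elimination of the dioxolane oxygen at −78 °C; the two new stereocentres are removed in the next step, so the epimer mixture is carried on and C9 comes unchanged from the chiral pool.

Step 6
Reactants: 8 methyl (6E)-6-{[tert-butyl(diphenyl)silyl]oxymethyl}-2-[(4S)-2,2-dimethyl-1,3-dioxolan-4-yl]-3-hydroxy-7-iodohept-6-enoate
Product: 10 methyl (2E,6E)-6-{[tert-butyl(diphenyl)silyl]oxymethyl}-2-[(4S)-2,2-dimethyl-1,3-dioxolan-4-yl]-7-iodohepta-2,6-dienoate, via mesylate 9 (not isolated)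
Conditions: MsCl, Et3N, CH2Cl2, 0 °C; then DBU, rt
Reagents that add atoms: none
Why: Mesylation and E1cB elimination should give the thermodynamically favoured trisubstituted enoate with C2 trans to the ester and cis to C9 (the C1=C10 geometry of the target), mesylate leaving in preference to the dioxolane oxygen.

Step 7
Reactants: 10 methyl (2E,6E)-6-{[tert-butyl(diphenyl)silyl]oxymethyl}-2-[(4S)-2,2-dimethyl-1,3-dioxolan-4-yl]-7-iodohepta-2,6-dienoate
Product: 11 methyl (2E,6E)-6-{[tert-butyl(diphenyl)silyl]oxymethyl}-2-[(1S)-1,2-dihydroxyethyl]-7-iodohepta-2,6-dienoate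
Conditions: PPTS (0.2 equiv), MeOH, 40 °C
Reagents that add atoms: none
Why: Acid-catalysed transacetalization removes the acetonide, the weak acid and methanol as solvent being chosen so that the γ-hydroxy methyl ester should not lactonize and the TBDPS ether survives.

Step 8
Reactants: 11 methyl (2E,6E)-6-{[tert-butyl(diphenyl)silyl]oxymethyl}-2-[(1S)-1,2-dihydroxyethyl]-7-iodohepta-2,6-dienoate
Product: 12 methyl (2E,6E)-6-{[tert-butyl(diphenyl)silyl]oxymethyl}-2-[(1S)-1-hydroxy-2-oxoethyl]-7-iodohepta-2,6-dienoate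
Conditions: TEMPO (0.1 equiv), PhI(OAc)2 (1.1 equiv), CH2Cl2, rt; used crude at once
Reagents that add atoms: none
Why: The TEMPO/PhI(OAc)2 oxidation is selective for the primary alcohol over the secondary allylic one and should give the α-hydroxy aldehyde without over-oxidation.

Step 9
Reactants: 13 2,2-dimethoxyacetaldehyde; 14 methyl prop-2-enoate (methyl acrylate)
Product: 15 methyl 3-hydroxy-4,4-dimethoxy-2-methylidenebutanoate (racemic)
Conditions: DABCO (0.5 equiv), 1,4-dioxane/H2O, rt
Reagents that add atoms: none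
Why: Morita–Baylis–Hillman reaction of an activated α,α-dialkoxy aldehyde with methyl acrylate under DABCO catalysis.

Step 10
Reactants: 15 methyl 3-hydroxy-4,4-dimethoxy-2-methylidenebutanoate
Product: 16 methyl (2Z)-2-(bromomethyl)-4,4-dimethoxybut-2-enoate
Conditions: NBS, Me2S, CH2Cl2, 0 °C → rt
Reagents that add atoms: N-bromosuccinimide, O=C1CCC(=O)N1Br
Why: Corey–Kim-type activation of the Baylis–Hillman alcohol followed by SN2′ attack of bromide is the standard route to (Z)-2-(bromomethyl)alk-2-enoates.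

Step 11
Reactants: 12 methyl (2E,6E)-6-{[tert-butyl(diphenyl)silyl]oxymethyl}-2-[(1S)-1-hydroxy-2-oxoethyl]-7-iodohepta-2,6-dienoate; 16 methyl (2Z)-2-(bromomethyl)-4,4-dimethoxybut-2-enoate
Product: 17 methyl (2E,6E)-6-{[tert-butyl(diphenyl)silyl]oxymethyl}-2-[(1S,2S,3R)-3-(dimethoxymethyl)-1,2-dihydroxy-4-(methoxycarbonyl)pent-4-en-1-yl]-7-iodohepta-2,6-dienoate
Conditions: In powder (1.5 equiv), THF/H2O (1:1), rt
Reagents that add atoms: none
Why: Indium-mediated Barbier allylation in water sets C7 and C8: the (Z)-γ-substituted allylindium should react through a chair transition state (C6 substituent and O8 syn), and chelation of indium by the free C9 hydroxyl and the aldehyde should direct attack to the 8,9-syn diol.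

Step 12
Reactants: 17 methyl (2E,6E)-6-{[tert-butyl(diphenyl)silyl]oxymethyl}-2-[(1S,2S,3R)-3-(dimethoxymethyl)-1,2-dihydroxy-4-(methoxycarbonyl)pent-4-en-1-yl]-7-iodohepta-2,6-dienoate
Product: 18 methyl (2E,6E)-2-[(1S,2S,3R)-1-acetoxy-3-(dimethoxymethyl)-2-hydroxy-4-(methoxycarbonyl)pent-4-en-1-yl]-6-{[tert-butyl(diphenyl)silyl]oxymethyl}-7-iodohepta-2,6-dienoate
Conditions: AcCl (1.05 equiv), 2,4,6-collidine, CH2Cl2, −78 → −40 °C
Reagents that add atoms: acetyl chloride, CC(=O)Cl
Why: Kinetic acylation at low temperature: the allylic C9 hydroxyl next to the planar C10 is far more accessible than the C8 hydroxyl flanked by the fully branched C7, so O9 should be acetylated selectively.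

Step 13
Reactants: 18 methyl (2E,6E)-2-[(1S,2S,3R)-1-acetoxy-3-(dimethoxymethyl)-2-hydroxy-4-(methoxycarbonyl)pent-4-en-1-yl]-6-{[tert-butyl(diphenyl)silyl]oxymethyl}-7-iodohepta-2,6-dienoate
Product: 19 methyl (2E,6E)-2-[(1S,2S,3R)-1-acetoxy-3-(dimethoxymethyl)-4-(methoxycarbonyl)-2-(2-methylpropanoyloxy)pent-4-en-1-yl]-6-{[tert-butyl(diphenyl)silyl]oxymethyl}-7-iodohepta-2,6-dienoate
Conditions: (i-PrCO)2O, DMAP, Et3N, CH2Cl2, 0 °C → rt
Reagents that add atoms: 2-methylpropanoic anhydride, CC(C)C(=O)OC(=O)C(C)C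
Why: DMAP-catalysed acylation of the one remaining, hindered secondary alcohol, which also removes the free O8 hydroxyl that could lactonize onto C12 or C14.

Step 14
Reactants: 19 methyl (2E,6E)-2-[(1S,2S,3R)-1-acetoxy-3-(dimethoxymethyl)-4-(methoxycarbonyl)-2-(2-methylpropanoyloxy)pent-4-en-1-yl]-6-{[tert-butyl(diphenyl)silyl]oxymethyl}-7-iodohepta-2,6-dienoate
Product: 20 methyl (2E,6E)-2-[(1S,2S,3R)-1-acetoxy-3-formyl-4-(methoxycarbonyl)-2-(2-methylpropanoyloxy)pent-4-en-1-yl]-6-{[tert-butyl(diphenyl)silyl]oxymethyl}-7-iodohepta-2,6-dienoate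
Conditions: LiBF4, MeCN/H2O (98:2), rt
Reagents that add atoms: water, O
Why: Mild Lewis-acid hydrolysis of the dimethyl acetal, which should leave the silyl ether and the esters intact and avoids base that would epimerize C7 or eliminate the C8 isobutyrate.

Step 15
Reactants: 20 methyl (2E,6E)-2-[(1S,2S,3R)-1-acetoxy-3-formyl-4-(methoxycarbonyl)-2-(2-methylpropanoyloxy)pent-4-en-1-yl]-6-{[tert-butyl(diphenyl)silyl]oxymethyl}-7-iodohepta-2,6-dienoate
Product: 22 methyl (3aS,4S,5S,6E,10E,11aR)-5-acetoxy-10-{[tert-butyl(diphenyl)silyl]oxymethyl}-3-methylidene-4-(2-methylpropanoyloxy)-2-oxo-2,3,3a,4,5,8,9,11a-octahydrocyclodeca[b]furan-6-carboxylate, via chromium alkoxide 21 (not isolated)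
Conditions: CrCl2 (10 equiv), NiCl2 (0.1 equiv), degassed DMSO/THF (3:1), syringe-pump addition of 20 to 0.002 M, rt; then PPTS (cat.), CH2Cl2, rt
Reagents that add atoms: none
Why: Zerovalent nickel inserts into the C5–I bond and hands the alkenyl group to trivalent chromium with retention of the C4=C5 geometry; the alkenylchromium adds only to the C6 aldehyde (esters, acrylate and silyl ether are inert), and the C6 alkoxide, completed by PPTS, closes onto the C12 methyl ester with loss of methanol. The closest known reaction type is the intramolecular Nozaki–Hiyama–Kishi alkenyl iodide–aldehyde cyclization used for medium and large carbocycles, followed by lactonization of a γ-hydroxy α-methylene ester. The ten-membered carbocycle closes by a 10-exo-trig addition to the carbonyl and the γ-lactone by a 5-exo-trig acyl substitution. C6 is set under control of C7: Felkin–Anh attack anti to the C8 branch with the acrylate inside, reinforced by 1,3-anti induction from the C8 acyloxy group, should give (6R), that is O6 trans to C11 and a trans-fused lactone. The step needs cyclization to beat oligomerization, which high dilution and the two chain-folding cis-trisubstituted alkenes (C9 and C2 cis on C10=C1, C3 and the metal cis on C4=C5) should secure, and it needs the base-sensitive aldehyde (acidic H7, β-isobutyrate) to survive, which the neutral conditions and the weakly nucleophilic chromium alkoxide allow.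

Step 16
Reactants: 22 methyl (3aS,4S,5S,6E,10E,11aR)-5-acetoxy-10-{[tert-butyl(diphenyl)silyl]oxymethyl}-3-methylidene-4-(2-methylpropanoyloxy)-2-oxo-2,3,3a,4,5,8,9,11a-octahydrocyclodeca[b]furan-6-carboxylate
Product: 23 methyl (3aS,4S,5S,6E,10E,11aR)-5-acetoxy-10-(hydroxymethyl)-3-methylidene-4-(2-methylpropanoyloxy)-2-oxo-2,3,3a,4,5,8,9,11a-octahydrocyclodeca[b]furan-6-carboxylate (target, CNP0242134.2)
Conditions: HF·pyridine, pyridine, THF, 0 °C → rt
Reagents that add atoms: none
Why: Buffered fluoride desilylation of the primary TBDPS ether, which should not touch the acetate, the isobutyrate, the methyl ester or the α-methylene lactone.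

Compound list
1 | tert-butyl(diphenyl)(prop-2-yn-1-yloxy)silane | C#CCO[Si](C(C)(C)C)(c1ccccc1)c1ccccc1 | starting material
2 | 3-bromoprop-1-ene (allyl bromide) | C=CCBr | starting material
3 | {[(2E)-2-(bromomethylidene)pent-4-en-1-yl]oxy}(tert-butyl)diphenylsilane | Br/C=C(/CO[Si](C(C)(C)C)(c1ccccc1)c1ccccc1)CC=C | intermediate
4 | {[(2E)-2-(iodomethylidene)pent-4-en-1-yl]oxy}(tert-butyl)diphenylsilane | I/C=C(/CO[Si](C(C)(C)C)(c1ccccc1)c1ccccc1)CC=C | intermediate
5 | (4E)-4-{[tert-butyl(diphenyl)silyl]oxymethyl}-5-iodopent-4-en-1-ol | I/C=C(/CO[Si](C(C)(C)C)(c1ccccc1)c1ccccc1)CCCO | intermediate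
6 | (4E)-4-{[tert-butyl(diphenyl)silyl]oxymethyl}-5-iodopent-4-enal | I/C=C(/CO[Si](C(C)(C)C)(c1ccccc1)c1ccccc1)CCC=O | intermediate
7 | methyl [(4S)-2,2-dimethyl-1,3-dioxolan-4-yl]acetate | COC(=O)C[C@H]1COC(C)(C)O1 | starting material
8 | methyl (6E)-6-{[tert-butyl(diphenyl)silyl]oxymethyl}-2-[(4S)-2,2-dimethyl-1,3-dioxolan-4-yl]-3-hydroxy-7-iodohept-6-enoate (epimers at C2 and C3) | COC(=O)C(C(O)CC/C(CO[Si](C(C)(C)C)(c1ccccc1)c1ccccc1)=C\I)[C@H]1COC(C)(C)O1 | intermediate
9 | 3-O-methanesulfonate of 8 (not isolated) | COC(=O)C(C(OS(C)(=O)=O)CC/C(CO[Si](C(C)(C)C)(c1ccccc1)c1ccccc1)=C\I)[C@H]1COC(C)(C)O1 | intermediate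
10 | methyl (2E,6E)-6-{[tert-butyl(diphenyl)silyl]oxymethyl}-2-[(4S)-2,2-dimethyl-1,3-dioxolan-4-yl]-7-iodohepta-2,6-dienoate | COC(=O)/C(=C/CC/C(CO[Si](C(C)(C)C)(c1ccccc1)c1ccccc1)=C\I)[C@H]1COC(C)(C)O1 | intermediate
11 | methyl (2E,6E)-6-{[tert-butyl(diphenyl)silyl]oxymethyl}-2-[(1S)-1,2-dihydroxyethyl]-7-iodohepta-2,6-dienoate | COC(=O)/C(=C/CC/C(CO[Si](C(C)(C)C)(c1ccccc1)c1ccccc1)=C\I)[C@H](O)CO | intermediate
12 | methyl (2E,6E)-6-{[tert-butyl(diphenyl)silyl]oxymethyl}-2-[(1S)-1-hydroxy-2-oxoethyl]-7-iodohepta-2,6-dienoate | COC(=O)/C(=C/CC/C(CO[Si](C(C)(C)C)(c1ccccc1)c1ccccc1)=C\I)[C@H](O)C=O | intermediate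
13 | 2,2-dimethoxyacetaldehyde | COC(OC)C=O | starting material
14 | methyl prop-2-enoate (methyl acrylate) | C=CC(=O)OC | starting material
15 | methyl 3-hydroxy-4,4-dimethoxy-2-methylidenebutanoate (racemic) | C=C(C(=O)OC)C(O)C(OC)OC | intermediate
16 | methyl (2Z)-2-(bromomethyl)-4,4-dimethoxybut-2-enoate | COC(=O)/C(CBr)=C/C(OC)OC | intermediate
17 | methyl (2E,6E)-6-{[tert-butyl(diphenyl)silyl]oxymethyl}-2-[(1S,2S,3R)-3-(dimethoxymethyl)-1,2-dihydroxy-4-(methoxycarbonyl)pent-4-en-1-yl]-7-iodohepta-2,6-dienoate | COC(OC)[C@H](C(=C)C(=O)OC)[C@H](O)[C@@H](O)/C(C(=O)OC)=C\CC/C(CO[Si](C(C)(C)C)(c1ccccc1)c1ccccc1)=C\I | intermediate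
18 | methyl (2E,6E)-2-[(1S,2S,3R)-1-acetoxy-3-(dimethoxymethyl)-2-hydroxy-4-(methoxycarbonyl)pent-4-en-1-yl]-6-{[tert-butyl(diphenyl)silyl]oxymethyl}-7-iodohepta-2,6-dienoate | COC(OC)[C@H](C(=C)C(=O)OC)[C@H](O)[C@@H](OC(C)=O)/C(C(=O)OC)=C\CC/C(CO[Si](C(C)(C)C)(c1ccccc1)c1ccccc1)=C\I | intermediate
19 | methyl (2E,6E)-2-[(1S,2S,3R)-1-acetoxy-3-(dimethoxymethyl)-4-(methoxycarbonyl)-2-(2-methylpropanoyloxy)pent-4-en-1-yl]-6-{[tert-butyl(diphenyl)silyl]oxymethyl}-7-iodohepta-2,6-dienoate | COC(OC)[C@H](C(=C)C(=O)OC)[C@H](OC(=O)C(C)C)[C@@H](OC(C)=O)/C(C(=O)OC)=C\CC/C(CO[Si](C(C)(C)C)(c1ccccc1)c1ccccc1)=C\I | intermediate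
20 | methyl (2E,6E)-2-[(1S,2S,3R)-1-acetoxy-3-formyl-4-(methoxycarbonyl)-2-(2-methylpropanoyloxy)pent-4-en-1-yl]-6-{[tert-butyl(diphenyl)silyl]oxymethyl}-7-iodohepta-2,6-dienoate | O=C[C@H](C(=C)C(=O)OC)[C@H](OC(=O)C(C)C)[C@@H](OC(C)=O)/C(C(=O)OC)=C\CC/C(CO[Si](C(C)(C)C)(c1ccccc1)c1ccccc1)=C\I | intermediate
21 | chromium alkoxide (drawn as the free alcohol) of methyl 2-[(1S,2S,3S,4E,8E,10R)-3-acetoxy-8-{[tert-butyl(diphenyl)silyl]oxymethyl}-10-hydroxy-4-(methoxycarbonyl)-2-(2-methylpropanoyloxy)cyclodeca-4,8-dien-1-yl]prop-2-enoate (not isolated) | O[C@@H]1/C=C(/CO[Si](C(C)(C)C)(c2ccccc2)c2ccccc2)CC/C=C(/C(=O)OC)[C@H](OC(C)=O)[C@@H](OC(=O)C(C)C)[C@H]1C(=C)C(=O)OC | intermediate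
22 | methyl (3aS,4S,5S,6E,10E,11aR)-5-acetoxy-10-{[tert-butyl(diphenyl)silyl]oxymethyl}-3-methylidene-4-(2-methylpropanoyloxy)-2-oxo-2,3,3a,4,5,8,9,11a-octahydrocyclodeca[b]furan-6-carboxylate | C=C1C(=O)O[C@@H]2/C=C(/CO[Si](C(C)(C)C)(c3ccccc3)c3ccccc3)CC/C=C(/C(=O)OC)[C@H](OC(C)=O)[C@@H](OC(=O)C(C)C)[C@@H]12 | intermediate
23 | methyl (3aS,4S,5S,6E,10E,11aR)-5-acetoxy-10-(hydroxymethyl)-3-methylidene-4-(2-methylpropanoyloxy)-2-oxo-2,3,3a,4,5,8,9,11a-octahydrocyclodeca[b]furan-6-carboxylate | C=C1C(=O)O[C@@H]2/C=C(/CO)CC/C=C(/C(=O)OC)[C@H](OC(C)=O)[C@@H](OC(=O)C(C)C)[C@@H]12 | target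

Total step count: 16. Longest linear sequence: 14 steps (steps 1–8, then 11–16).

The three steps most likely to fail:

First, the macrocyclization (step 15). Intermolecular coupling may outrun the ten-membered closure, the alkenylchromium may be protonated before it reaches the aldehyde, or facial selectivity at C6 may be poor. The fallback changes the organometallic manifold from stoichiometric chromium to rhodium catalysis on boron. Setting out from 19, Miyaura borylation of the alkenyl iodide (B2pin2, PdCl2(dppf), KOPh, toluene, 50 °C) would give the pinacol alkenylboronate acetal F1. LiBF4 in wet MeCN would then unmask the boronate aldehyde F2. With [Rh(cod)OH]2 (cat.) in dioxane/H2O at high dilution, the alkenylrhodium should add 1,2 to the aldehyde, since the α-substituted acrylate and the trisubstituted enoate are poor conjugate acceptors. PPTS would complete the lactonization, and the route is rejoined at 22.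

Second, the site-selective acetylation (step 12). Discrimination between the two secondary hydroxyls may be insufficient, or the acetyl group may migrate from O9 to O8 during the slow second acylation. The fallback reverses the order of acylation through a cyclic orthoester. Setting out from 17, trimethyl orthoisobutyrate and PPTS (CH2Cl2, rt) would give the cyclic 8,9-orthoisobutyrate F3. Brief treatment with aqueous acetic acid should open it so that the acyl group stays on the more hindered oxygen, giving the 8-O-isobutyrate 9-alcohol F4. Ac2O/DMAP would then acetylate the free allylic C9 hydroxyl, coming back at 19.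

Third, the fragment union (step 11). The allylindium may lose methoxide by 1,4-elimination, the α-hydroxy aldehyde may self-condense or epimerize at C9 in water, or the chelation-controlled facial selectivity may erode. The fallback replaces the Barbier reaction by a Lewis-acid-mediated allylstannane addition through an open transition state. Setting out from 16, Bu3SnLi (THF, −78 °C) would give the allylstannane F5. With 12 and MgBr2·OEt2 (CH2Cl2, −20 °C) it should add to the magnesium chelate of the α-hydroxy aldehyde in the Keck sense (syn,syn whatever the stannane geometry), coming back at 17.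

Further compounds
F1 | step 15 | methyl (2E,6E)-2-[(1S,2S,3R)-1-acetoxy-3-(dimethoxymethyl)-4-(methoxycarbonyl)-2-(2-methylpropanoyloxy)pent-4-en-1-yl]-6-{[tert-butyl(diphenyl)silyl]oxymethyl}-7-(4,4,5,5-tetramethyl-1,3,2-dioxaborolan-2-yl)hepta-2,6-dienoate | COC(OC)[C@H](C(=C)C(=O)OC)[C@H](OC(=O)C(C)C)[C@@H](OC(C)=O)/C(C(=O)OC)=C\CC/C(CO[Si](C(C)(C)C)(c1ccccc1)c1ccccc1)=C\B1OC(C)(C)C(C)(C)O1
F2 | step 15 | methyl (2E,6E)-2-[(1S,2S,3R)-1-acetoxy-3-formyl-4-(methoxycarbonyl)-2-(2-methylpropanoyloxy)pent-4-en-1-yl]-6-{[tert-butyl(diphenyl)silyl]oxymethyl}-7-(4,4,5,5-tetramethyl-1,3,2-dioxaborolan-2-yl)hepta-2,6-dienoate | O=C[C@H](C(=C)C(=O)OC)[C@H](OC(=O)C(C)C)[C@@H](OC(C)=O)/C(C(=O)OC)=C\CC/C(CO[Si](C(C)(C)C)(c1ccccc1)c1ccccc1)=C\B1OC(C)(C)C(C)(C)O1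
F3 | step 12 | cyclic 8,9-O-(1-methoxy-2-methylpropylidene) orthoester of 17 (epimers at the orthoester carbon) | COC(OC)[C@H](C(=C)C(=O)OC)[C@@H]1OC(OC)(C(C)C)O[C@H]1/C(C(=O)OC)=C\CC/C(CO[Si](C(C)(C)C)(c2ccccc2)c2ccccc2)=C\I
F4 | step 12 | methyl (2E,6E)-6-{[tert-butyl(diphenyl)silyl]oxymethyl}-2-[(1S,2S,3R)-3-(dimethoxymethyl)-1-hydroxy-4-(methoxycarbonyl)-2-(2-methylpropanoyloxy)pent-4-en-1-yl]-7-iodohepta-2,6-dienoate | COC(OC)[C@H](C(=C)C(=O)OC)[C@H](OC(=O)C(C)C)[C@@H](O)/C(C(=O)OC)=C\CC/C(CO[Si](C(C)(C)C)(c1ccccc1)c1ccccc1)=C\I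
F5 | step 11 | methyl (2Z)-4,4-dimethoxy-2-[(tributylstannyl)methyl]but-2-enoate | COC(=O)/C(C[Sn](CCCC)(CCCC)CCCC)=C/C(OC)OC
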